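**Retrosynthetic overview**
1. Carotane numbering is used: C1 (quaternary, C15 methyl, β), C2, C3, C4 (OH β, isopropyl α), C5 (ring-fusion H, α), C6 (O, α), C7, C8 (C14 methyl)=C9, C10 (O, α). The two angelates go on last, onto dauc-8-ene-4β,6α,10α-triol; C10–O and the C8=C9 alkene come from SN2′ hydride opening of a 9α,10α-epoxide, and C6–OH from a C4–OH-directed reduction of a 7,9-dien-6-one whose C5 is set trans by equilibration.
2. The seven-membered ring is traced back to a cyclobutane (C1, C5, C9, C10) fused to a cyclopentanone (C5–C6–C7–C8–C9): in the forward sense a tertiary radical at C8 breaks the C5–C9 bond, giving C8=C9 and a C5 radical stabilised by the C6 ketone (two-carbon ring enlargement).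
3. Key disconnection: the cyclobutane is opened to a cyclopent-2-enone and an isopropenyl group, so C1–C5 and C9–C10 are made in one intramolecular enone–alkene [2+2] photocycloaddition that also closes the five-membered ring C1–C5 and sets the C1 quaternary centre.
4. Enabling feature: C5–C6–C7–C8–C9 of the seven-membered ring is a masked cyclopentenone (C6 carbonyl, C5=C9) with C10–C1 inserted into its C5–C9 bond, and C1 is 1,5 to C5 across C2–C3–C4, so the alkene hangs on the enone α-carbon by a three-carbon tether whose carbinol C4 steers the face. Ring order: cyclopentenone (temporary), then cyclopentane and cyclobutane together (key step), then the seven-membered ring (fragmentation).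
5. The photosubstrate comes from (S)-terpinen-4-ol (source of C4; ozonolysis, double methylenation, Wacker oxidation) and 1,1-dimethoxypropan-2-one (aldol, cyclodehydration, tertiary oxalate as radical precursor).

Key step: step 7

Assumption: (S)-(+)-terpinen-4-ol is used in high enantiomeric purity (material of low optical purity would be enriched first); its carbinol carbon becomes C4 and fixes the absolute configuration of the series.

Step 1
Reactants: 1 (S)-terpinen-4-ol
Product: 3 (3S)-3-hydroxy-6-oxo-3-(propan-2-yl)heptanal, via ozonide 2 (not isolated)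
Conditions: O3, CH2Cl2, −78 °C; then PPh3, −78 to 25 °C; crude product used at once
Reagents that add atoms: ozone, [O-][O+]=O
Why: Ozonolysis with reductive work-up cleaves the only C=C bond to the future C6 aldehyde and C1 methyl ketone and leaves the carbinol centre (C4), the source of all later stereocontrol, untouched.

Step 2
Reactants: 3 (3S)-3-hydroxy-6-oxo-3-(propan-2-yl)heptanal
Product: 4 (4S)-7-methyl-4-(propan-2-yl)octa-1,7-dien-4-ol
Conditions: Ph3PCH3Br (4 equiv), KOt-Bu (4 equiv), THF, 0 °C; then 3, −78 to 25 °C
Reagents that add atoms: methyltriphenylphosphonium bromide, C[P+](c1ccccc1)(c1ccccc1)c1ccccc1.[Br-]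
Why: Wittig methylenation of both carbonyl groups with excess ylide turns the aldehyde into a vinyl group (C6, C7) and the methyl ketone into the isopropenyl group (C1=C10, C15), the tertiary alkoxide being inert.

Step 3
Reactants: 4 (4S)-7-methyl-4-(propan-2-yl)octa-1,7-dien-4-ol
Product: 5 (4S)-4-hydroxy-7-methyl-4-(propan-2-yl)oct-7-en-2-one
Conditions: PdCl2 (10 mol %), CuCl (30 mol %), O2 (1 atm), DMF/H2O (7:1), 25 °C
Reagents that add atoms: water, O
Why: Tsuji–Wacker oxidation converts only the monosubstituted alkene into the methyl ketone (Markovnikov), since 1,1-disubstituted alkenes are poor substrates, and gives the β-hydroxy ketone with C6 as carbonyl and C7 as methyl.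

Step 4
Reactants: 5 (4S)-4-hydroxy-7-methyl-4-(propan-2-yl)oct-7-en-2-one; 6 1,1-dimethoxypropan-2-one
Product: 8 (6S)-2,6-dihydroxy-1,1-dimethoxy-2,9-dimethyl-6-(propan-2-yl)dec-9-en-4-one (both C2 epimers), via dilithium enolate 7 (not isolated)
Conditions: LiN(i-Pr)2 (2.2 equiv), THF, −78 °C; then 6, −78 °C; AcOH quench at −78 °C
Reagents that add atoms: none
Why: After alkoxide formation the kinetic enolate forms at the methyl group (the other α-carbon is a neopentyl-type CH2) and adds to the activated ketone of 6 (aldol addition), which brings in C8 with its methyl and C9 as a masked aldehyde; the new carbinol centre (C8) is uncontrolled, which is harmless because it becomes sp2 in step 8.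

Step 5
Reactants: 8 (6S)-2,6-dihydroxy-1,1-dimethoxy-2,9-dimethyl-6-(propan-2-yl)dec-9-en-4-one
Product: 10 4-hydroxy-2-[(3R)-3-hydroxy-2,6-dimethylhept-6-en-3-yl]-4-methylcyclopent-2-en-1-one (both epimers at the ring carbinol), via keto aldehyde 9 (not isolated)
Conditions: LiBF4, MeCN/H2O (98:2), 50 °C; then pyrrolidine (0.3 equiv), AcOH (0.3 equiv), THF, 25 °C
Reagents that add atoms: none
Why: Mild acetal hydrolysis frees a non-enolisable α-hydroxy aldehyde (C9), and amine-catalysed intramolecular aldol (Mannich-type) condensation from C5, the only ketone α-carbon that can reach it through a five-membered ring, gives the cyclopent-2-enone, the amine leaving from C9 in preference to the tertiary OH on C4.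

Step 6
Reactants: 10 4-hydroxy-2-[(3R)-3-hydroxy-2,6-dimethylhept-6-en-3-yl]-4-methylcyclopent-2-en-1-one
Product: 11 3-[(3R)-3-hydroxy-2,6-dimethylhept-6-en-3-yl]-1-methyl-4-oxocyclopent-2-en-1-yl methyl oxalate (both epimers at the ring carbinol carbon)
Conditions: ClC(O)CO2Me (1.5 equiv), pyridine, DMAP (cat.), CH2Cl2, 0 °C
Reagents that add atoms: methyl chlorooxoacetate, COC(=O)C(=O)Cl
Why: Acylation under nucleophilic catalysis is expected at the less hindered ring carbinol (C8–OH) and not at the isopropyl-flanked C4–OH, and installs the tertiary oxalate as radical precursor; β-elimination is not a concern because it would give a cyclopentadienone.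

Step 7
Reactants: 11 3-[(3R)-3-hydroxy-2,6-dimethylhept-6-en-3-yl]-1-methyl-4-oxocyclopent-2-en-1-yl methyl oxalate
Product: 12 methyl 10-hydroxy-4,7-dimethyl-2-oxo-10-(propan-2-yl)tricyclo[5.3.0.0(1,5)]decan-4-yl oxalate (cyclobutane C1–C5–C9–C10 in carotane numbering; C15 methyl, C6 and 4-OH on one face of the new cyclopentane, isopropyl and the cyclobutane edge C9–C10 on the other; both C8 epimers)
Conditions: hν (366 nm, Pyrex), degassed CH2Cl2 (5 mM), 0 °C
Reagents that add atoms: none
Why: Excitation of the cyclopentenone and intersystem crossing give the triplet enone, whose α-carbon C5 bonds first to the internal alkene carbon C1, and the resulting 1,4-biradical (C9, C10) closes to the cyclobutane after spin inversion, so the straight (fused) adduct with the C1–C5 and C9–C10 bonds results. The closest known reaction type is the intramolecular enone–alkene [2+2] photocycloaddition of 2-(pent-4-enyl)cycloalk-2-enones, including 4-methylpent-4-enyl tethers that create a ring-fusion quaternary methyl carbon. Two rings close: the cyclopentane C1–C2–C3–C4–C5 in a 5-exo mode with respect to the alkene (1,5-closure) and the cyclobutane C1–C5–C9–C10 by biradical recombination, while the seven-membered ring is still latent. C1 and C5 are fixed relative to each other by the obligatory cis fusion of the bicyclo[3.2.0]heptane (C15 methyl cis to C6), C9 by the cis fusion of cyclobutane and cyclopentanone, and the absolute sense by C4: in the non-polar solvent its OH is hydrogen-bonded to the C6 carbonyl, which places the tether on one face and the isopropyl group on the other, so that the C15 methyl ends cis to the 4-OH. The step needs straight rather than crossed regiochemistry (secured by the three-carbon tether on the α-carbon), facial selectivity (secured by C4 as described, the epimeric C8 centre being remote from the first bond-forming site) and excitation of the enone only (secured by irradiation above 350 nm, where the oxalate does not absorb).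

Step 8
Reactants: 12 methyl 10-hydroxy-4,7-dimethyl-2-oxo-10-(propan-2-yl)tricyclo[5.3.0.0(1,5)]decan-4-yl oxalate
Product: 13 4β-hydroxydauc-8-en-6-one (both C5 epimers)
Conditions: Bu3SnH (1.5 equiv, syringe pump), AIBN (0.2 equiv), toluene, 110 °C, 5 mM
Reagents that add atoms: none
Why: Bu3Sn• adds to the oxalate and releases the tertiary C8 radical (Barton–McCombie-type deoxygenation of a tertiary methyl oxalate), a cyclobutylcarbinyl radical that undergoes strain-driven β-scission of the ring-fusion bond C5–C9 because only this gives a tertiary α-keto radical (C9–C10 scission would give a primary radical), the known radical fragmentation of [2+2] photoadducts to ring-enlarged ketones; hydrogen transfer to C5 is not expected to be face-selective and C5 is set in step 10.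

Step 9
Reactants: 13 4β-hydroxydauc-8-en-6-one (both C5 epimers)
Product: 15 4β-hydroxydauca-7,9-dien-6-one (both C5 epimers), via silyl dienol ether 14 (not isolated)
Conditions: TBSOTf (1.1 equiv), Et3N, CH2Cl2, −78 °C; then DDQ (1.2 equiv), 2,6-lutidine, CH2Cl2, 0 °C
Reagents that add atoms: none
Why: Soft enolisation occurs toward the doubly activated C7 to give the 6-silyloxy-6,8-diene, and DDQ abstracts hydride from the allylic C10 (dehydrogenation of a dienol ether to the linear dienone, as used for steroidal 4,6-dien-3-ones), which removes the labile β,γ-unsaturated ketone and places an alkene at C9=C10 for oxygenation.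

Step 10
Reactants: 15 4β-hydroxydauca-7,9-dien-6-one (both C5 epimers)
Product: 16 (3R,3aR,8aR)-3-hydroxy-6,8a-dimethyl-3-(propan-2-yl)-2,3,3a,8a-tetrahydroazulen-4(1H)-one (5α-H, trans-fused 4β-hydroxydauca-7,9-dien-6-one)
Conditions: DBU (1 equiv), toluene, 60 °C
Reagents that add atoms: none
Why: C5–H is the only enolisable position of the linear dienone, so base equilibrates C5 alone, and the trans-fused epimer (C6 trans to the isopropyl group and cis to the 4β-OH, which can hydrogen-bond to the carbonyl) should be favoured; a reversible retro-aldol opening at C4–C5 would return to the same arrangement.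

Step 11
Reactants: 16 trans-fused 4β-hydroxydauca-7,9-dien-6-one
Product: 17 9α,10α-epoxy-4β-hydroxydauc-7-en-6-one
Conditions: mCPBA (1.1 equiv), NaHCO3, CH2Cl2, 0 °C
Reagents that add atoms: 3-chloroperoxybenzoic acid, OOC(=O)c1cccc(Cl)c1
Why: Prilezhaev epoxidation takes place at the more electron-rich γ,δ-alkene C9=C10 of the dienone and from the α face, anti to the β-C15 methyl on the adjacent quaternary C1, which sets the C10–O bond α.

Step 12
Reactants: 17 9α,10α-epoxy-4β-hydroxydauc-7-en-6-one
Product: 18 9α,10α-epoxydauc-7-ene-4β,6α-diol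
Conditions: Me4NBH(OAc)3 (5 equiv), MeCN/AcOH (1:1), −30 °C
Reagents that add atoms: none
Why: Saksena–Evans reduction: the C4–OH exchanges onto boron and delivers hydride intramolecularly to the β face of the C6 carbonyl (1,2-reduction, anti-1,3-diol), giving the 6α-alcohol, with no other hydroxyl present to compete.

Step 13
Reactants: 18 9α,10α-epoxydauc-7-ene-4β,6α-diol
Product: 19 (3R,3aS,4S,8R,8aS)-6,8a-dimethyl-3-(propan-2-yl)-1,2,3,3a,4,5,8,8a-octahydroazulene-3,4,8-triol (dauc-8-ene-4β,6α,10α-triol)
Conditions: i-Bu2AlH (5 equiv), CH2Cl2, −78 to 0 °C; aq. KNaC4H4O6 work-up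
Reagents that add atoms: none
Why: i-Bu2AlH is known to open vinyl epoxides in the SN2′ sense: hydride adds to the alkene terminus C7, the double bond moves to C8=C9 and the C9–O bond breaks, so the C10–O bond keeps its α configuration and the trisubstituted ring alkene of the target is formed.

Step 14
Reactants: 19 dauc-8-ene-4β,6α,10α-triol; 20 angelic acid [(2Z)-2-methylbut-2-enoic acid]
Product: 22 (3R,3aS,4S,8R,8aS)-3-hydroxy-6,8a-dimethyl-3-(propan-2-yl)-1,2,3,3a,4,5,8,8a-octahydroazulene-4,8-diyl bis[(2Z)-2-methylbut-2-enoate], via mixed anhydride 21 (not isolated)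
Conditions: 20 (6 equiv), 2,4,6-trichlorobenzoyl chloride (6 equiv), Et3N (6 equiv), toluene, 25 °C; then 19, toluene, 80 °C
Reagents that add atoms: none
Why: Acylation by the preformed mixed anhydride of angelic acid (Yamaguchi-type, no nucleophilic catalyst) is the established way to make angelates without Z to E isomerisation; both secondary alcohols are esterified and the tertiary C4–OH is not.

**Compound list**
1 | (S)-terpinen-4-ol, (1S)-4-methyl-1-(propan-2-yl)cyclohex-3-en-1-ol | CC(C)[C@]1(O)CCC(C)=CC1 | starting material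
2 | ozonide of 1, 6-methyl-3-(propan-2-yl)-7,8,9-trioxabicyclo[4.2.1]nonan-3-ol (carbinol centre as in 1; not isolated) | CC(C)[C@@]1(O)CC2OC(C)(CC1)OO2 | intermediate
3 | (3S)-3-hydroxy-6-oxo-3-(propan-2-yl)heptanal | CC(C)[C@@](O)(CC=O)CCC(C)=O | intermediate
4 | (4S)-7-methyl-4-(propan-2-yl)octa-1,7-dien-4-ol | CC(C)[C@@](O)(CC=C)CCC(C)=C | intermediate
5 | (4S)-4-hydroxy-7-methyl-4-(propan-2-yl)oct-7-en-2-one | CC(C)[C@@](O)(CC(C)=O)CCC(C)=C | intermediate
6 | 1,1-dimethoxypropan-2-one | CC(=O)C(OC)OC | starting material
7 | dilithium alkoxide–enolate of 5 (not isolated) | CC(C)[C@@](O[Li])(CC(=C)O[Li])CCC(C)=C | intermediate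
8 | (6S)-2,6-dihydroxy-1,1-dimethoxy-2,9-dimethyl-6-(propan-2-yl)dec-9-en-4-one (both C2 epimers) | CC(C)[C@@](O)(CC(=O)CC(C)(O)C(OC)OC)CCC(C)=C | intermediate
9 | (6S)-2,6-dihydroxy-2,9-dimethyl-4-oxo-6-(propan-2-yl)dec-9-enal (both C2 epimers; not isolated) | CC(C)[C@@](O)(CC(=O)CC(C)(O)C=O)CCC(C)=C | intermediate
10 | 4-hydroxy-2-[(3R)-3-hydroxy-2,6-dimethylhept-6-en-3-yl]-4-methylcyclopent-2-en-1-one (both epimers at the ring carbinol) | CC(C)[C@@](O)(C1=CC(C)(O)CC1=O)CCC(C)=C | intermediate
11 | 3-[(3R)-3-hydroxy-2,6-dimethylhept-6-en-3-yl]-1-methyl-4-oxocyclopent-2-en-1-yl methyl oxalate (both epimers at the ring carbinol carbon) | CC(C)[C@@](O)(C1=CC(C)(OC(=O)C(=O)OC)CC1=O)CCC(C)=C | intermediate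
12 | methyl 10-hydroxy-4,7-dimethyl-2-oxo-10-(propan-2-yl)tricyclo[5.3.0.0(1,5)]decan-4-yl oxalate (7-methyl cis to 10-OH and to C2; isopropyl cis to the cyclobutane CH2; both epimers at C4 of this name, which is C8 of the carotane numbering) | O=C1CC(C)(OC(=O)C(=O)OC)[C@@H]2C[C@@]3(C)CC[C@@](O)(C(C)C)[C@@]123 | intermediate
13 | 4β-hydroxydauc-8-en-6-one, 3-hydroxy-6,8a-dimethyl-3-(propan-2-yl)-2,3,3a,5,8,8a-hexahydroazulen-4(1H)-one (both C5 epimers) | O=C1CC(C)=CC[C@@]2(C)CC[C@@](O)(C(C)C)C12 | intermediate
14 | 6-(tert-butyldimethylsilyloxy)dauca-6,8-dien-4β-ol (both C5 epimers; not isolated) | CC(C)(C)[Si](C)(C)OC1=CC(C)=CC[C@@]2(C)CC[C@@](O)(C(C)C)C12 | intermediate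
15 | 4β-hydroxydauca-7,9-dien-6-one (both C5 epimers) | O=C1C=C(C)C=C[C@@]2(C)CC[C@@](O)(C(C)C)C12 | intermediate
16 | (3R,3aR,8aR)-3-hydroxy-6,8a-dimethyl-3-(propan-2-yl)-2,3,3a,8a-tetrahydroazulen-4(1H)-one (trans-fused 4β-hydroxydauca-7,9-dien-6-one) | O=C1C=C(C)C=C[C@@]2(C)CC[C@@](O)(C(C)C)[C@H]12 | intermediate
17 | 9α,10α-epoxy-4β-hydroxydauc-7-en-6-one | O=C1C=C(C)[C@H]2O[C@H]2[C@@]3(C)CC[C@@](O)(C(C)C)[C@H]13 | intermediate
18 | 9α,10α-epoxydauc-7-ene-4β,6α-diol | O[C@H]1C=C(C)[C@H]2O[C@H]2[C@@]3(C)CC[C@@](O)(C(C)C)[C@H]13 | intermediate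
19 | (3R,3aS,4S,8R,8aS)-6,8a-dimethyl-3-(propan-2-yl)-1,2,3,3a,4,5,8,8a-octahydroazulene-3,4,8-triol (dauc-8-ene-4β,6α,10α-triol) | O[C@H]1CC(C)=C[C@@H](O)[C@@]2(C)CC[C@@](O)(C(C)C)[C@H]12 | intermediate
20 | angelic acid, (2Z)-2-methylbut-2-enoic acid | C/C=C(/C)C(=O)O | starting material
21 | (2Z)-2-methylbut-2-enoic 2,4,6-trichlorobenzoic anhydride (not isolated) | C/C=C(/C)C(=O)OC(=O)c1c(Cl)cc(Cl)cc1Cl | intermediate
22 | (3R,3aS,4S,8R,8aS)-3-hydroxy-6,8a-dimethyl-3-(propan-2-yl)-1,2,3,3a,4,5,8,8a-octahydroazulene-4,8-diyl bis[(2Z)-2-methylbut-2-enoate] | C/C=C(/C)C(=O)O[C@H]1CC(C)=C[C@@H](OC(=O)/C(C)=C\C)[C@@]2(C)CC[C@@](O)(C(C)C)[C@H]12 | target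

Total step count: 14. Longest linear sequence: 14 steps (1 to 22).

**Steps most likely to fail**

Step 8. The C8 radical may take hydrogen from the stannane before the ring opens, or a tin ketyl formed at C6 may open the α-keto cyclobutane at C1–C5. The fallback avoids any hydrogen-atom donor and any tin. It sets out from 12: the methyl oxalate is saponified with CsOH (1 equiv, THF/H2O, 0 °C) to the caesium oxalate F3, which is irradiated with blue LEDs in the presence of Ir[dF(CF3)ppy]2(dtbbpy)PF6 (1 mol %) in DME/DMF containing water. Single-electron oxidation and loss of two CO2 should give the same C8 radical, β-scission follows, and the C5 α-keto radical is reduced by the photocatalyst to the enolate and protonated. This comes back to the route at 13.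

Step 5. During acetal hydrolysis the C4 hydroxyl may add to the isopropenyl group under acid (cyclic ether formation), or the β-hydroxy ketone may dehydrate. The fallback uses no acid. It sets out from 5: the same kinetic enolate is added to 1-[(tert-butyldimethylsilyl)oxy]propan-2-one to give the silyloxy aldol F1, Bu4NF (THF, 0 °C) gives the triol F2, and TEMPO (cat.)/PhI(OAc)2 oxidises the primary alcohol to the aldehyde. This is the keto aldehyde 9, so the fallback comes back to the route at 9, which is cyclised with pyrrolidine/AcOH to 10 as before.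

Step 13. Hydride may open the epoxide directly at the allylic C9 (SN2) instead of adding to C7 (SN2′), which would leave the alkene at C7=C8. The fallback makes the alkene shift while C6 is still a ketone. It sets out from 17: SmI2 (2.2 equiv, THF/MeOH, −78 °C) reduces the γ,δ-epoxy enone to a dienolate that is protonated at C7, giving the β,γ-unsaturated hydroxy ketone F4 with the alkene at C8=C9 and the C10–O bond intact. Et3SiCl/imidazole then silylates the secondary C10–OH to the silyl ether F5, so that only the C4–OH can direct the reduction; Me4NBH(OAc)3 gives the 6α-alcohol F6; and HF·pyridine removes the silyl group. This comes back to the route at 19.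

**Further compounds**
F1 | step 5 | (6S)-1-[(tert-butyldimethylsilyl)oxy]-2,6-dihydroxy-2,9-dimethyl-6-(propan-2-yl)dec-9-en-4-one (both C2 epimers) | CC(C)[C@@](O)(CC(=O)CC(C)(O)CO[Si](C)(C)C(C)(C)C)CCC(C)=C
F2 | step 5 | (6S)-1,2,6-trihydroxy-2,9-dimethyl-6-(propan-2-yl)dec-9-en-4-one (both C2 epimers) | CC(C)[C@@](O)(CC(=O)CC(C)(O)CO)CCC(C)=C
F3 | step 8 | caesium 10-hydroxy-4,7-dimethyl-2-oxo-10-(propan-2-yl)tricyclo[5.3.0.0(1,5)]decan-4-yl oxalate (stereochemistry as in 12) | O=C1CC(C)(OC(=O)C(=O)[O-])[C@@H]2C[C@@]3(C)CC[C@@](O)(C(C)C)[C@@]123.[Cs+]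
F4 | step 13 | 4β,10α-dihydroxydauc-8-en-6-one (5α-H) | O=C1CC(C)=C[C@@H](O)[C@@]2(C)CC[C@@](O)(C(C)C)[C@H]12
F5 | step 13 | 4β-hydroxy-10α-(triethylsilyloxy)dauc-8-en-6-one (5α-H) | O=C1CC(C)=C[C@@H](O[Si](CC)(CC)CC)[C@@]2(C)CC[C@@](O)(C(C)C)[C@H]12
F6 | step 13 | 10α-(triethylsilyloxy)dauc-8-ene-4β,6α-diol | O[C@H]1CC(C)=C[C@@H](O[Si](CC)(CC)CC)[C@@]2(C)CC[C@@](O)(C(C)C)[C@H]12
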